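## Structural features

The target is a germacranolide: a ten-membered carbocycle C1–C10 with an α-methylene-γ-butyrolactone trans-fused across C6–C7 (lactone oxygen on C6, C11 on C7, exocyclic C13, carbonyl C12). Four contiguous stereocentres lie on one edge of the ring: C6 (R), C7 (S), C8 (S, esterified with (S)-2-methylbutanoic acid) and C9 (S, free hydroxyl); the oxygens on C8 and C9 are syn (threo). The ring holds two trisubstituted alkenes, C1=C10 and C4=C5, both with the ring carbons cis (both E by the sequence rule, because C14 is a formyl group and C15 a hydroxymethyl group). The fragile groups are the two Michael acceptors (α-methylene lactone, C1=C10–C14 enal), the C9 carbinol (allylic, β to the formyl group, vicinal to an ester, so open to acyl shift and elimination) and the enolisable stereocentre of the side-chain acid. The real difficulty is closing a medium ring with two defined alkene geometries next to the densely oxygenated C6–C9 segment while keeping both acceptors out of most of the route. The key step uses the array C2–C1=C10(C14)–C9(OH): a β-alkyl-α-(hydroxyalkyl)acrylate, which is the formal adduct of an alkyl nucleophile (C2–C4 with C15), a propiolate (C1, C10, C14) and an α-alkoxy aldehyde (C9 carrying C8, C7, C6 and the lactone).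

## Logic of the disconnections

**39 ⇒ 38 ⇒ 35 + 36 ⇒ 34.** The O9–Si and O15–Si bonds, the O8–acyl bond and the O8–benzyl bond are cut. The C9 carbinol and the primary allylic alcohol are the groups most exposed to acyl shift and oxidation, so they are unveiled last. The side chain goes on after all hydride and enolate chemistry, so its stereocentre never meets base. The gain is a core (34) with three orthogonal protecting groups and a purchasable chiral acid (36). The demands are an oxidative debenzylation that spares two Michael acceptors, an acylation of a hindered secondary alcohol without ketene formation, and an acidic fluoride source that does not promote O8→O9 acyl migration.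

**34 ⇒ 33 ⇒ 32 ⇒ 28.** The C11=C13 bond is cut and the C14 formyl group is traced back to the methyl ester that the key step delivers. No reagent reduces an enoate beside a γ-lactone. With C13 in place first, the lactone carbinol carbon is allylic, so a global hydride reduction (33) followed by an allylic-selective oxidant restores the lactone and gives the enal in one operation. The gain is that 28 carries neither acceptor of the target. The demands are enolisation at C11 only and an oxidant that acts on an allylic lactol and a primary allylic alcohol but not on ethers.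

**28 ⇒ 27 ⇒ 26.** C4=C5 is cut (ring-closing metathesis), together with the O9–Si bond. C4=C5 is the one ring bond whose two carbons can each end as a cheap terminal alkene (C5 from the sugar terminus, C4 from the alkyl fragment), and the ring-cis geometry needed is the one a ten-membered ring prefers. The gain is an acyclic triene. The demands are high dilution, a catalyst that engages a 1,1-disubstituted alkene bearing an allylic silyloxy group, and a capped C9 hydroxyl.

**26 ⇒ 21 + 22 + 16.** C1–C2 and C9–C10 are cut in one operation. The enoate sector falls into a four-carbon alkyl donor, a three-carbon alkyne and a seven-carbon aldehyde that already holds C6, C7 and C8. The demands are syn addition across the alkyne, a configurationally stable alkenylmetal, chelation control at C9 and selectivity for the aldehyde over lactone and ester.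

**16 ⇒ 15 ⇒ 13 ⇒ 12 ⇒ 10 ⇒ 9.** The aldehyde is traced to a primary alcohol (15). The lactone C12–O6 bond and C9 are traced to a furanoside (13, 12) in which O6 is the ring oxygen and C9 the anomeric carbon. The O8–benzyl bond is cut, and in 10 the carboxyl is parked as a lactone on O8. In the all-cis furanose the acetic acid arm and O8 are cis, so closure on O8 is unavoidable once O8 is free; an order that alkylates O8 beside an open ester arm is not workable. The closure is therefore accepted (10), the lactone is opened with hydroxide and both oxygens are alkylated (12). Hydrolysis and reduction of the lactol give a 1,4-diol whose only five-membered lactone is the trans one on O6. The aldehyde is regenerated by oxidation just before use, because a direct acid-mediated switch from lactol to lactone-aldehyde would expose an epimerisable α-alkoxy aldehyde to acid and compete with lactol-acid and acylal forms. The demand is furanoside hydrolysis in the presence of the PMB ether.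

**9 ⇒ 8 ⇒ 7 ⇒ 6 ⇒ 5 ⇒ 3 ⇒ 1.** The terminal alkene carbon on C5 is cut (methylenation of the sugar C5 aldehyde), as is the C7–C11 bond (olefination of the sugar C3 ketone, then hydrogenation). 1 supplies C8 and C6 (sugar C2 and C4) in the right absolute sense. Its 1,2-acetonide is cis to the C4 side chain, so hydrogen can only arrive from the opposite face, which sets C7. The gain is three of the four ring stereocentres from the chiral pool. The demands are no epimerisation α to the ketone (hence a base-free oxidant and a stabilised ylide instead of a phosphonate anion) and no closure of the ester on O5 after desilylation (hence the tert-butyl ester).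

**21 ⇒ 20 ⇒ 18 ⇒ 17.** The C3–C4 bond is cut (alkenyl anion at C4, two-carbon epoxide for C2–C3), then the C2–I bond. A route through an unsymmetrical diol with two primary hydroxyls would rest on a monosilylation that should favour the less hindered homoallylic oxygen, the wrong one. Starting from 17, silicon is on the allylic oxygen before the second oxygen exists. The demand is that the alkenyllithium is trapped cold.

## Other disconnections considered

**Alternative 1:** Cut C4=C5 and C11=C13, with a temporary C5–C11 bond held in a cyclobutene (A2). In the forward step, under ethylene, (H2IMes)Cl2Ru=CH(C6H4-2-OiPr) (second-generation Hoveyda–Grubbs catalyst) would open the cyclobutene of A2. Methylene goes to C11 (creating C11=C13) and the carbene to C5, which then closes on the C4 alkene to give the ten-membered dienal A1.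
- In favour: ring strain drives initiation, and the carbene is generated on C5 within the molecule, so the catalyst need not load onto a hindered alkene. This is better than the plain diene closure chosen here. The exocyclic methylene arises in the same event, without enolate chemistry.
- Also in favour: A1 already holds the enal and the ester. Only desilylation at O6/O12, allylic oxidation to the lactone and final desilylation remain, a clearly shorter endgame than the eight steps after the key step here.
- Against: A2 needs a stereodefined cis-3,4-disubstituted cyclobutene carrying most of the stereochemical information, with no chiral-pool entry in sight. The opening must be regioselective (ruthenium on C5, not C11). Under ethylene the C5 carbene can be capped to a vinyl group, after which the closure is the same metathesis as in the chosen plan. The enal and the epimerisable ester would sit through hot carbene chemistry.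
- Comparison: equal or better on ring closure and on post-cyclisation step count; worse on access to the substrate and on convergence.

**Alternative 2:** Cut C8–C9 and reconnect C1–C6. In the forward step, KH with 18-crown-6 would convert the cyclohexenol A4 into its alkoxide, and a [3,3] shift would give the cyclodecadienone A3.
- In favour: the step is unimolecular and charge-accelerated and needs no dilution or metal, which is better than a medium-ring metathesis on entropic grounds. The ring-cis C4=C5 bond is inherited from the cyclohexene. C8 and C9 are set together from an E and a Z enol ether through a chair array.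
- Against: the ring-cis C1=C10 bond requires the cis-dialkenyl isomer reacting with the C1–C2 ring bond axial (as A4 is drawn), a less favourable arrangement than the usual one that gives a ring-trans alkene. A4 carries two geometrically pure enol ethers on a tertiary carbinol. Both of its stereocentres are consumed, so the absolute configuration must be relayed.
- Also against: A3 lacks the entire lactone. Regioselective C7 alkylation, reduction of the C6 ketone to the R carbinol, C14 oxidation and MOM/PMB differentiation remain, well over the eight steps of the present endgame.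
- Comparison: better on the ring-forming event and the C4=C5 geometry; weaker on C1=C10 geometry, on C6/C7 control and on step economy.

**Alternative 3:** Cut C2–C3. In the forward step, KN(SiMe3)2 would deprotonate the allylic sulfone of the acyclic bromo sulfone A6 at C3, and the carbanion would displace the allylic bromide at C2 to give macrocycle A5.
- In favour: both alkene geometries and all four stereocentres are fixed before ring closure, so the closure carries no stereochemical risk. This is better than the metathesis chosen here, which must set the C4=C5 geometry while closing. Sulfone alkylation at high dilution is a well-tried macrocyclisation, and the C9–C10 sector of A6 could still be made by the three-component coupling.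
- Against: the sulfone costs its installation and a reductive removal next to two allylic systems (alkene migration, over-reduction). SN2′ attack and γ-alkylation of the ambident anion may compete. A6 is a long linear chain with six protecting groups. After A5, C12, C14 and C15 are all still alcohols, so three triethylsilyl ethers must be differentiated before oxidation, lactonisation and the PMB-to-acyl exchange.
- Comparison: equal or better on geometric security of the ring closure; worse on step count and protecting-group load.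

Key step: step 15

Remarks on the chemistry (assumptions):
- Germacrane numbering of the target is used for all intermediates. Pentose positions are called sugar C1–C5 (sugar C1 = C9, C2 = C8, C3 = C7, C4 = C6, C5 = C5).
- Anomeric or lactol mixtures (2, 10–13, 33), the alkene mixture 5 and the C11 epimers 30 and 31 are carried on as mixtures, because the stereo-element concerned is removed later. Their SMILES leave it undefined.
- TBDPS = tert-butyldiphenylsilyl, TBS = tert-butyldimethylsilyl, TES = triethylsilyl, PMB = 4-methoxybenzyl.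

## Route

Step 1
Reactants: 1 D-arabinose
Product: 3 5-O-TBDPS-1,2-O-isopropylidene-β-D-arabinofuranose, via silyl ether 2 (not isolated)
Conditions: TBDPSCl, imidazole, DMF, 0 °C to rt; concentrate; acetone, Me2C(OMe)2, TsOH·H2O (cat.), rt
Reagents that add atoms: tert-butyl(chloro)diphenylsilane CC(C)(C)[Si](Cl)(c1ccccc1)c1ccccc1; 2,2-dimethoxypropane COC(C)(C)OC
Why: Primary-selective silyl ether formation locks the pentose as a furanose, and thermodynamic isopropylidene acetal formation can then only engage the cis O1/O2 pair of the β-furanose, leaving O3 free; no stereocentre is created.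

Step 2
Reactants: 3 5-O-TBDPS-1,2-O-isopropylidene-β-D-arabinofuranose
Product: 5 tert-butyl (5-O-TBDPS-3-deoxy-1,2-O-isopropylidene-β-D-threo-pentofuranos-3-ylidene)acetate (E/Z mixture), via ketone 4 (not isolated)
Conditions: IBX, EtOAc, 75 °C; filter; Ph3P=CHCO2t-Bu, 50 °C
Reagents that add atoms: tert-butyl (triphenylphosphoranylidene)acetate CC(C)(C)OC(=O)C=P(c1ccccc1)(c1ccccc1)c1ccccc1
Why: IBX oxidation is neutral, so the sugar C4 centre α to the new ketone is not enolised, and the strained, electron-poor 3-ulose is taken straight into a Wittig olefination with a stabilised, weakly basic ylide; both alkene isomers converge in step 3.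

Step 3
Reactants: 5 tert-butyl (5-O-TBDPS-3-deoxy-1,2-O-isopropylidene-β-D-threo-pentofuranos-3-ylidene)acetate
Product: 6 3-C-(2-tert-butoxy-2-oxoethyl)-5-O-TBDPS-3-deoxy-1,2-O-isopropylidene-β-D-lyxofuranose
Conditions: H2 (1 atm), Pd/C (10% palladium on carbon), EtOAc, rt
Reagents that add atoms: none
Why: Heterogeneous catalytic hydrogenation; the acetonide and the sugar C4 side chain both shield the upper face of the cis-fused bicycle, so hydrogen should add from the lower face and place the acetate arm cis to O2 and C5, which is the C7 configuration of the target (the same facial bias is known for hydride reduction of ketone 4).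

Step 4
Reactants: 6 3-C-(2-tert-butoxy-2-oxoethyl)-5-O-TBDPS-3-deoxy-1,2-O-isopropylidene-β-D-lyxofuranose
Product: 7 3-C-(2-tert-butoxy-2-oxoethyl)-3-deoxy-1,2-O-isopropylidene-β-D-lyxofuranose
Conditions: Bu4NF, AcOH, THF, 0 °C to rt
Reagents that add atoms: none
Why: Fluoride-mediated desilylation; acetic acid buffering and the bulk of the tert-butyl ester should suppress closure of the freed O5 onto the cis acetate arm.

Step 5
Reactants: 7 3-C-(2-tert-butoxy-2-oxoethyl)-3-deoxy-1,2-O-isopropylidene-β-D-lyxofuranose
Product: 8 3-C-(2-tert-butoxy-2-oxoethyl)-3-deoxy-1,2-O-isopropylidene-β-D-lyxo-pentodialdo-1,4-furanose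
Conditions: Dess–Martin periodinane, NaHCO3, CH2Cl2, 0 °C to rt
Reagents that add atoms: none
Why: Dess–Martin oxidation of a primary alcohol under buffered, non-basic conditions, chosen so that the α-alkoxy aldehyde does not epimerise at sugar C4; the crude aldehyde is used at once.

Step 6
Reactants: 8 3-C-(2-tert-butoxy-2-oxoethyl)-3-deoxy-1,2-O-isopropylidene-β-D-lyxo-pentodialdo-1,4-furanose
Product: 9 3-C-(2-tert-butoxy-2-oxoethyl)-3,5,6-trideoxy-1,2-O-isopropylidene-β-D-lyxo-hex-5-enofuranose
Conditions: Ph3PCH3Br, KN(SiMe3)2, THF, −78 °C to 0 °C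
Reagents that add atoms: methyltriphenylphosphonium bromide C[P+](c1ccccc1)(c1ccccc1)c1ccccc1.[Br-]
Why: Wittig methylenation with a salt-free, non-stabilised ylide at low temperature, the standard conversion of sugar dialdofuranoses into vinyl compounds; the tert-butyl ester is inert and no stereocentre is formed.

Step 7
Reactants: 9 3-C-(2-tert-butoxy-2-oxoethyl)-3,5,6-trideoxy-1,2-O-isopropylidene-β-D-lyxo-hex-5-enofuranose
Product: 10 methyl 3-C-(carboxymethyl)-3,5,6-trideoxy-D-lyxo-hex-5-enofuranoside 2,3-γ-lactone (anomers)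
Conditions: HCl (1.25 M in MeOH), rt to 40 °C
Reagents that add atoms: methanol CO
Why: Acid-catalysed transacetalisation (Fischer-type glycosidation) removes the acetonide; the freed O2 hydroxyl, cis to the acetate arm, then lactonises with loss of the tert-butyl group, and the furanoside ring is kept as the protecting group for C9 and O6.

Step 8
Reactants: 10 methyl 3-C-(carboxymethyl)-3,5,6-trideoxy-D-lyxo-hex-5-enofuranoside 2,3-γ-lactone
Product: 12 4-methoxybenzyl [methyl 3,5,6-trideoxy-2-O-(4-methoxybenzyl)-D-lyxo-hex-5-enofuranosid-3-C-yl]acetate, via lithium carboxylate 11 (not isolated)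
Conditions: LiOH·H2O, THF/H2O, rt; evaporate, dry; NaH, PMBCl, Bu4NI (cat.), DMF, 0 °C to rt
Reagents that add atoms: lithium hydroxide [Li+].[OH-]; 4-methoxybenzyl chloride COc1ccc(CCl)cc1
Why: Saponification opens the lactone to a carboxylate that cannot relactonise, and a double Williamson-type alkylation then gives the O8 PMB ether and the PMB ester together; no stereocentre is touched.

Step 9
Reactants: 12 4-methoxybenzyl [methyl 3,5,6-trideoxy-2-O-(4-methoxybenzyl)-D-lyxo-hex-5-enofuranosid-3-C-yl]acetate
Product: 13 4-methoxybenzyl [3,5,6-trideoxy-2-O-(4-methoxybenzyl)-D-lyxo-hex-5-enofuranos-3-C-yl]acetate (lactol)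
Conditions: 1 M HCl (aq), THF, 45 °C
Reagents that add atoms: water O
Why: Acid hydrolysis of a furanoside, which is far faster than that of pyranosides and should proceed in dilute aqueous acid that PMB ethers tolerate; any PMB ester hydrolysed to the acid converges in step 10.

Step 10
Reactants: 13 4-methoxybenzyl [3,5,6-trideoxy-2-O-(4-methoxybenzyl)-D-lyxo-hex-5-enofuranos-3-C-yl]acetate
Product: 15 (4S,5R)-5-ethenyl-4-[(1S)-2-hydroxy-1-(4-methoxybenzyloxy)ethyl]oxolan-2-one, via diol ester 14 (not isolated)
Conditions: NaBH4, MeOH, 0 °C; AcOH quench; PPTS (cat.), toluene, 50 °C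
Reagents that add atoms: none
Why: Borohydride reduces the lactol through its open hydroxy-aldehyde form, and the released O6 hydroxyl closes on the ester by acid-catalysed lactonisation, the five-membered lactone being favoured over the six-membered one through O9; the trans relation of C5 and C8 on the lactone follows from the all-cis furanose.

Step 11
Reactants: 15 (4S,5R)-5-ethenyl-4-[(1S)-2-hydroxy-1-(4-methoxybenzyloxy)ethyl]oxolan-2-one
Product: 16 (2S)-2-[(2R,3S)-2-ethenyl-5-oxooxolan-3-yl]-2-(4-methoxybenzyloxy)acetaldehyde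
Conditions: Dess–Martin periodinane, NaHCO3, CH2Cl2, 0 °C
Reagents that add atoms: none
Why: Buffered Dess–Martin oxidation gives the α-alkoxy aldehyde without base or strong acid, so C8 should keep its configuration; 16 is used directly in step 15.

Step 12
Reactants: 17 2-bromoprop-2-en-1-ol
Product: 18 [(2-bromoprop-2-en-1-yl)oxy](tert-butyl)diphenylsilane
Conditions: TBDPSCl, imidazole, CH2Cl2, rt
Reagents that add atoms: tert-butyl(chloro)diphenylsilane CC(C)(C)[Si](Cl)(c1ccccc1)c1ccccc1
Why: Silyl ether formation on a primary allylic alcohol; it fixes the silyl group on the future C15 oxygen before the second oxygen function exists.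

Step 13
Reactants: 18 [(2-bromoprop-2-en-1-yl)oxy](tert-butyl)diphenylsilane
Product: 20 3-{[tert-butyl(diphenyl)silyl]oxymethyl}but-3-en-1-ol, via alkenyllithium 19 (not isolated)
Conditions: t-BuLi (2.1 equiv), Et2O, −78 °C; ethylene oxide, BF3·OEt2, −78 °C
Reagents that add atoms: oxirane C1CO1
Why: Bromine–lithium exchange gives the 2-lithioallyl silyl ether, which opens the BF3-activated epoxide at −78 °C (organolithium–epoxide opening under Lewis acid assistance) and so adds C2 and C3 with the hydroxyl on C2.

Step 14
Reactants: 20 3-{[tert-butyl(diphenyl)silyl]oxymethyl}but-3-en-1-ol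
Product: 21 tert-butyl[(4-iodo-2-methylidenebutyl)oxy]diphenylsilane
Conditions: I2, PPh3, imidazole, CH2Cl2, 0 °C to rt
Reagents that add atoms: iodine II
Why: Appel-type iodination (Garegg–Samuelsson conditions) of a primary homoallylic alcohol by SN2 displacement of the alkoxyphosphonium ion; silyl ether and alkene are unaffected.

Step 15
Reactants: 21 tert-butyl[(4-iodo-2-methylidenebutyl)oxy]diphenylsilane; 22 methyl propiolate; 16 (2S)-2-[(2R,3S)-2-ethenyl-5-oxooxolan-3-yl]-2-(4-methoxybenzyloxy)acetaldehyde
Product: 26 methyl (2E)-2-[(1S,2S)-2-[(2R,3S)-2-ethenyl-5-oxooxolan-3-yl]-1-hydroxy-2-(4-methoxybenzyloxy)ethyl]-6-{[tert-butyl(diphenyl)silyl]oxymethyl}hepta-2,6-dienoate, via alkyllithium 23 (not isolated), via alkylcopper 24 (not isolated), via alkenylcopper 25 (not isolated)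
Conditions: 21, t-BuLi (2 equiv), Et2O, −78 °C; CuBr·SMe2, THF, −78 to −40 °C; 22, −78 °C; 16 premixed with MgBr2·OEt2 in CH2Cl2, −78 °C; NH4Cl (aq)
Reagents that add atoms: none
Why: Iodine–lithium exchange on 21 and transmetalation to CuBr·SMe2 should give alkylcopper 24, which adds across the triple bond of 22 by syn carbocupration (alkyl to the unsubstituted alkyne carbon, copper to the carbon α to the ester), forming C1–C2 and placing C2 and copper cis in 25. At −78 °C the α-cuprio acrylate should hold its configuration, since isomerisation through the copper allenolate needs higher temperature, and it then adds to the formyl carbon of 16 with retention at the alkenyl carbon, forming C9–C10; the closest known reaction type is the tandem carbocupration–aldol of propiolates that leads to β-substituted Morita–Baylis–Hillman-type adducts. No ring is closed. The only new stereocentre, C9, is controlled by C8 through a five-membered magnesium chelate between the formyl oxygen and the PMB ether oxygen (Cram chelate model), in which the alkenyl group attacks the face away from the lactone-bearing C7 substituent and should give the 8,9-syn (threo) 9S carbinol. The alkene geometry (C2 cis to C9, ester trans to C2) follows from syn addition plus retention and is what the later ring-cis C1=C10 bond needs. Selectivity for the aldehyde over lactone and ester rests on the low nucleophilicity and basicity of the organocopper and on Lewis-acid activation of the chelated aldehyde only, so the C8 proton is not at risk. The step needs an unbroken cold one-pot sequence and a slight excess of 25 over the more valuable 16.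

Step 16
Reactants: 26 methyl (2E)-2-[(1S,2S)-2-[(2R,3S)-2-ethenyl-5-oxooxolan-3-yl]-1-hydroxy-2-(4-methoxybenzyloxy)ethyl]-6-{[tert-butyl(diphenyl)silyl]oxymethyl}hepta-2,6-dienoate
Product: 27 the C9 tert-butyldimethylsilyl ether of 26
Conditions: TBSOTf, 2,6-lutidine, CH2Cl2, −78 to 0 °C
Reagents that add atoms: tert-butyldimethylsilyl trifluoromethanesulfonate CC(C)(C)[Si](C)(C)OS(=O)(=O)C(F)(F)F
Why: Silylation of a hindered secondary allylic alcohol with a silyl triflate and a non-nucleophilic base; the cap keeps C9 out of the later allylic oxidation and is removed together with the C15 silyl group.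

Step 17
Reactants: 27 the C9 tert-butyldimethylsilyl ether of 26
Product: 28 methyl 9-(TBSO)-15-(TBDPSO)-8-(PMBO)germacra-1(10),4-dien-12,6-olid-14-oate (both ring alkenes ring-cis)
Conditions: (H2IMes)(PCy3)Cl2Ru=CHPh (second-generation Grubbs catalyst, 10 mol%), toluene (1 mM), 90 °C, argon purge
Reagents that add atoms: none
Why: Ring-closing metathesis; the catalyst should load on the monosubstituted C5 vinyl group and close on the 1,1-disubstituted C4 alkene with loss of ethene, the pre-set cis C1=C10 bond and the lactone holding the chain ends together. The ring-cis (4E by the sequence rule) trisubstituted alkene is expected because a ten-membered ring that already holds a cis alkene and a trans-fused lactone accommodates a further cis alkene with less strain.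

Step 18
Reactants: 28 methyl 9-(TBSO)-15-(TBDPSO)-8-(PMBO)germacra-1(10),4-dien-12,6-olid-14-oate
Product: 32 methyl 9-(TBSO)-15-(TBDPSO)-8-(PMBO)germacra-1(10),4,11(13)-trien-12,6-olid-14-oate, via lithium enolate 29 (not isolated), via Mannich base 30 (not isolated), via ammonium iodide 31 (not isolated)
Conditions: LiN(SiMe3)2, THF, −78 °C; CH2=NMe2+ I−, −78 to 0 °C; MeI, MeOH, rt; NaHCO3 (aq), CH2Cl2, rt
Reagents that add atoms: N,N-dimethylmethyleneiminium iodide C=[N+](C)C.[I-]
Why: Eschenmoser methylenation: the lactone enolate is aminomethylated (Mannich reaction), the amine is quaternised and trimethylamine is eliminated to give the exocyclic alkene. The enoate has no α-hydrogen and its γ-carbon C2 is trans to the ester, so only C11 should be deprotonated; C7 is not α to the carbonyl and cannot epimerise.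

Step 19
Reactants: 32 methyl 9-(TBSO)-15-(TBDPSO)-8-(PMBO)germacra-1(10),4,11(13)-trien-12,6-olid-14-oate
Product: 33 9-(TBSO)-15-(TBDPSO)-8-(PMBO)-6,12-epoxygermacra-1(10),4,11(13)-triene-12,14-diol (lactol epimers)
Conditions: iBu2AlH (5 equiv), CH2Cl2, −78 to −40 °C; KNaC4H4O6 (aq)
Reagents that add atoms: none
Why: iBu2AlH reduces the enoate in 1,2-fashion to the primary allylic alcohol and the lactone to the lactol; any material reduced further to the allylic 6,12-diol is expected to converge in step 20.

Step 20
Reactants: 33 9-(TBSO)-15-(TBDPSO)-8-(PMBO)-6,12-epoxygermacra-1(10),4,11(13)-triene-12,14-diol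
Product: 34 9-(TBSO)-15-(TBDPSO)-8-(PMBO)-14-oxogermacra-1(10),4,11(13)-trien-12,6-olide
Conditions: MnO2 (activated, excess), CH2Cl2, rt
Reagents that add atoms: none
Why: Allylic oxidation with MnO2: the primary allylic C14 alcohol gives the enal and the α-methylene lactol (an allylic hemiacetal) is oxidised back to the α-methylene lactone, a known way to form such lactones; ethers and silyl ethers are inert.

Step 21
Reactants: 34 9-(TBSO)-15-(TBDPSO)-8-(PMBO)-14-oxogermacra-1(10),4,11(13)-trien-12,6-olide
Product: 35 8-hydroxy-9-(TBSO)-15-(TBDPSO)-14-oxogermacra-1(10),4,11(13)-trien-12,6-olide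
Conditions: DDQ, CH2Cl2/pH 7 phosphate buffer (10:1), 0 °C to rt
Reagents that add atoms: none
Why: Oxidative cleavage of the PMB ether by DDQ (hydride abstraction from the electron-rich benzylic position, then hydrolysis); the electron-poor enal and lactone alkenes and the silyl ethers are not expected to react.

Step 22
Reactants: 35 8-hydroxy-9-(TBSO)-15-(TBDPSO)-14-oxogermacra-1(10),4,11(13)-trien-12,6-olide; 36 (S)-2-methylbutanoic acid
Product: 38 9-(TBSO)-15-(TBDPSO)-8-[(2S)-2-methylbutanoyloxy]-14-oxogermacra-1(10),4,11(13)-trien-12,6-olide, via mixed anhydride 37 (not isolated)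
Conditions: 36, 2,4,6-Cl3C6H2COCl, Et3N, THF, rt; then 35, DMAP, toluene, rt
Reagents that add atoms: none
Why: Yamaguchi esterification, suited to hindered secondary alcohols; acyl transfer from the mixed anhydride through the acylpyridinium ion avoids a ketene, so the α-stereocentre of the acid should be kept.

Step 23
Reactants: 38 9-(TBSO)-15-(TBDPSO)-8-[(2S)-2-methylbutanoyloxy]-14-oxogermacra-1(10),4,11(13)-trien-12,6-olide
Product: 39 (1(10)E,4E,6R,7S,8S,9S)-9,15-dihydroxy-8-[(2S)-2-methylbutanoyloxy]-14-oxogermacra-1(10),4,11(13)-trien-12,6-olide (CNP0331447.1)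
Conditions: HF·pyridine, pyridine, THF, 0 °C to rt
Reagents that add atoms: none
Why: Fluoride-mediated cleavage of both silyl ethers under mildly acidic conditions, chosen so that no alkoxide forms at O9 that could take the acyl group from O8 or add to the Michael acceptors.

## Compound list

1 | D-arabinose | O=C[C@@H](O)[C@H](O)[C@H](O)CO | starting material
2 | 5-O-TBDPS-D-arabinofuranose (anomers) | CC(C)(C)[Si](c1ccccc1)(c1ccccc1)OC[C@H]1OC(O)[C@@H](O)[C@@H]1O | intermediate
3 | 5-O-TBDPS-1,2-O-isopropylidene-β-D-arabinofuranose | CC(C)(C)[Si](c1ccccc1)(c1ccccc1)OC[C@H]1O[C@H]2OC(C)(C)O[C@H]2[C@@H]1O | intermediate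
4 | 5-O-TBDPS-1,2-O-isopropylidene-β-D-threo-pentofuranos-3-ulose | CC(C)(C)[Si](c1ccccc1)(c1ccccc1)OC[C@H]1O[C@H]2OC(C)(C)O[C@H]2C1=O | intermediate
5 | tert-butyl (5-O-TBDPS-3-deoxy-1,2-O-isopropylidene-β-D-threo-pentofuranos-3-ylidene)acetate (E/Z mixture) | CC(C)(C)[Si](c1ccccc1)(c1ccccc1)OC[C@H]1O[C@H]2OC(C)(C)O[C@H]2C1=CC(=O)OC(C)(C)C | intermediate
6 | 3-C-(2-tert-butoxy-2-oxoethyl)-5-O-TBDPS-3-deoxy-1,2-O-isopropylidene-β-D-lyxofuranose | CC(C)(C)[Si](c1ccccc1)(c1ccccc1)OC[C@H]1O[C@H]2OC(C)(C)O[C@H]2[C@H]1CC(=O)OC(C)(C)C | intermediate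
7 | 3-C-(2-tert-butoxy-2-oxoethyl)-3-deoxy-1,2-O-isopropylidene-β-D-lyxofuranose | OC[C@H]1O[C@H]2OC(C)(C)O[C@H]2[C@H]1CC(=O)OC(C)(C)C | intermediate
8 | 3-C-(2-tert-butoxy-2-oxoethyl)-3-deoxy-1,2-O-isopropylidene-β-D-lyxo-pentodialdo-1,4-furanose | O=C[C@H]1O[C@H]2OC(C)(C)O[C@H]2[C@H]1CC(=O)OC(C)(C)C | intermediate
9 | 3-C-(2-tert-butoxy-2-oxoethyl)-3,5,6-trideoxy-1,2-O-isopropylidene-β-D-lyxo-hex-5-enofuranose | C=C[C@H]1O[C@H]2OC(C)(C)O[C@H]2[C@H]1CC(=O)OC(C)(C)C | intermediate
10 | methyl 3-C-(carboxymethyl)-3,5,6-trideoxy-D-lyxo-hex-5-enofuranoside 2,3-γ-lactone (cis-fused, vinyl on the lactone face; anomers) | C=C[C@H]1OC(OC)[C@H]2OC(=O)C[C@@H]12 | intermediate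
11 | lithium (methyl 3,5,6-trideoxy-D-lyxo-hex-5-enofuranosid-3-C-yl)acetate | C=C[C@H]1OC(OC)[C@@H](O)[C@H]1CC(=O)[O-].[Li+] | intermediate
12 | 4-methoxybenzyl [methyl 3,5,6-trideoxy-2-O-(4-methoxybenzyl)-D-lyxo-hex-5-enofuranosid-3-C-yl]acetate | C=C[C@H]1OC(OC)[C@@H](OCc2ccc(OC)cc2)[C@H]1CC(=O)OCc1ccc(OC)cc1 | intermediate
13 | 4-methoxybenzyl [3,5,6-trideoxy-2-O-(4-methoxybenzyl)-D-lyxo-hex-5-enofuranos-3-C-yl]acetate (lactol) | C=C[C@H]1OC(O)[C@@H](OCc2ccc(OC)cc2)[C@H]1CC(=O)OCc1ccc(OC)cc1 | intermediate
14 | 4-methoxybenzyl (3S,4R)-4-hydroxy-3-[(1S)-2-hydroxy-1-(4-methoxybenzyloxy)ethyl]hex-5-enoate | C=C[C@@H](O)[C@H](CC(=O)OCc1ccc(OC)cc1)[C@@H](CO)OCc1ccc(OC)cc1 | intermediate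
15 | (4S,5R)-5-ethenyl-4-[(1S)-2-hydroxy-1-(4-methoxybenzyloxy)ethyl]oxolan-2-one | C=C[C@H]1OC(=O)C[C@@H]1[C@H](OCc1ccc(OC)cc1)CO | intermediate
16 | (2S)-2-[(2R,3S)-2-ethenyl-5-oxooxolan-3-yl]-2-(4-methoxybenzyloxy)acetaldehyde | C=C[C@H]1OC(=O)C[C@@H]1[C@H](OCc1ccc(OC)cc1)C=O | intermediate
17 | 2-bromoprop-2-en-1-ol | C=C(Br)CO | starting material
18 | [(2-bromoprop-2-en-1-yl)oxy](tert-butyl)diphenylsilane | C=C(Br)CO[Si](c1ccccc1)(c1ccccc1)C(C)(C)C | intermediate
19 | [3-(TBDPS-oxy)prop-1-en-2-yl]lithium | C=C([Li])CO[Si](c1ccccc1)(c1ccccc1)C(C)(C)C | intermediate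
20 | 3-{[tert-butyl(diphenyl)silyl]oxymethyl}but-3-en-1-ol | C=C(CCO)CO[Si](c1ccccc1)(c1ccccc1)C(C)(C)C | intermediate
21 | tert-butyl[(4-iodo-2-methylidenebutyl)oxy]diphenylsilane | C=C(CO[Si](c1ccccc1)(c1ccccc1)C(C)(C)C)CCI | intermediate
22 | methyl propiolate | C#CC(=O)OC | starting material
23 | [3-(TBDPS-oxymethyl)but-3-en-1-yl]lithium | [Li]CCC(=C)CO[Si](c1ccccc1)(c1ccccc1)C(C)(C)C | intermediate
24 | [3-(TBDPS-oxymethyl)but-3-en-1-yl]copper | [Cu]CCC(=C)CO[Si](c1ccccc1)(c1ccccc1)C(C)(C)C | intermediate
25 | methyl (2Z)-2-cuprio-6-(TBDPS-oxymethyl)hepta-2,6-dienoate (copper cis to C2) | COC(=O)/C([Cu])=C/CCC(=C)CO[Si](c1ccccc1)(c1ccccc1)C(C)(C)C | intermediate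
26 | methyl (2E)-2-[(1S,2S)-2-[(2R,3S)-2-ethenyl-5-oxooxolan-3-yl]-1-hydroxy-2-(4-methoxybenzyloxy)ethyl]-6-{[tert-butyl(diphenyl)silyl]oxymethyl}hepta-2,6-dienoate | C=C[C@H]1OC(=O)C[C@@H]1[C@H](OCc1ccc(OC)cc1)[C@@H](O)/C(C(=O)OC)=C\CCC(=C)CO[Si](c1ccccc1)(c1ccccc1)C(C)(C)C | intermediate
27 | C9 tert-butyldimethylsilyl ether of 26 | C=C[C@H]1OC(=O)C[C@@H]1[C@H](OCc1ccc(OC)cc1)[C@@H](O[Si](C)(C)C(C)(C)C)/C(C(=O)OC)=C\CCC(=C)CO[Si](c1ccccc1)(c1ccccc1)C(C)(C)C | intermediate
28 | methyl 9-(TBSO)-15-(TBDPSO)-8-(PMBO)germacra-1(10),4-dien-12,6-olid-14-oate (ring-cis alkenes; C6–C9 as drawn in 39) | C1C(=O)O[C@@H]2/C=C(/CO[Si](c3ccccc3)(c3ccccc3)C(C)(C)C)CC/C=C(/C(=O)OC)[C@H](O[Si](C)(C)C(C)(C)C)[C@@H](OCc3ccc(OC)cc3)[C@@H]12 | intermediate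
29 | lithium enolate of 28 (O-lithio ketene acetal at C11–C12) | C1=C(O[Li])O[C@@H]2/C=C(/CO[Si](c3ccccc3)(c3ccccc3)C(C)(C)C)CC/C=C(/C(=O)OC)[C@H](O[Si](C)(C)C(C)(C)C)[C@@H](OCc3ccc(OC)cc3)[C@@H]12 | intermediate
30 | 11-(dimethylaminomethyl) derivative of 28 (C11 epimers) | CN(C)CC1C(=O)O[C@@H]2/C=C(/CO[Si](c3ccccc3)(c3ccccc3)C(C)(C)C)CC/C=C(/C(=O)OC)[C@H](O[Si](C)(C)C(C)(C)C)[C@@H](OCc3ccc(OC)cc3)[C@@H]12 | intermediate
31 | trimethylammonium iodide derived from 30 | C[N+](C)(C)CC1C(=O)O[C@@H]2/C=C(/CO[Si](c3ccccc3)(c3ccccc3)C(C)(C)C)CC/C=C(/C(=O)OC)[C@H](O[Si](C)(C)C(C)(C)C)[C@@H](OCc3ccc(OC)cc3)[C@@H]12.[I-] | intermediate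
32 | methyl 9-(TBSO)-15-(TBDPSO)-8-(PMBO)germacra-1(10),4,11(13)-trien-12,6-olid-14-oate | C=C1C(=O)O[C@@H]2/C=C(/CO[Si](c3ccccc3)(c3ccccc3)C(C)(C)C)CC/C=C(/C(=O)OC)[C@H](O[Si](C)(C)C(C)(C)C)[C@@H](OCc3ccc(OC)cc3)[C@@H]12 | intermediate
33 | 9-(TBSO)-15-(TBDPSO)-8-(PMBO)-6,12-epoxygermacra-1(10),4,11(13)-triene-12,14-diol (lactol epimers) | C=C1C(O)O[C@@H]2/C=C(/CO[Si](c3ccccc3)(c3ccccc3)C(C)(C)C)CC/C=C(/CO)[C@H](O[Si](C)(C)C(C)(C)C)[C@@H](OCc3ccc(OC)cc3)[C@@H]12 | intermediate
34 | 9-(TBSO)-15-(TBDPSO)-8-(PMBO)-14-oxogermacra-1(10),4,11(13)-trien-12,6-olide | C=C1C(=O)O[C@@H]2/C=C(/CO[Si](c3ccccc3)(c3ccccc3)C(C)(C)C)CC/C=C(/C=O)[C@H](O[Si](C)(C)C(C)(C)C)[C@@H](OCc3ccc(OC)cc3)[C@@H]12 | intermediate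
35 | 8-hydroxy-9-(TBSO)-15-(TBDPSO)-14-oxogermacra-1(10),4,11(13)-trien-12,6-olide | C=C1C(=O)O[C@@H]2/C=C(/CO[Si](c3ccccc3)(c3ccccc3)C(C)(C)C)CC/C=C(/C=O)[C@H](O[Si](C)(C)C(C)(C)C)[C@@H](O)[C@@H]12 | intermediate
36 | (S)-2-methylbutanoic acid | CC[C@H](C)C(O)=O | starting material
37 | (2S)-2-methylbutanoic 2,4,6-trichlorobenzoic anhydride | CC[C@H](C)C(=O)OC(=O)c1c(Cl)cc(Cl)cc1Cl | intermediate
38 | 9-(TBSO)-15-(TBDPSO)-8-[(2S)-2-methylbutanoyloxy]-14-oxogermacra-1(10),4,11(13)-trien-12,6-olide | C=C1C(=O)O[C@@H]2/C=C(/CO[Si](c3ccccc3)(c3ccccc3)C(C)(C)C)CC/C=C(/C=O)[C@H](O[Si](C)(C)C(C)(C)C)[C@@H](OC(=O)[C@@H](C)CC)[C@@H]12 | intermediate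
39 | (1(10)E,4E,6R,7S,8S,9S)-9,15-dihydroxy-8-[(2S)-2-methylbutanoyloxy]-14-oxogermacra-1(10),4,11(13)-trien-12,6-olide (CNP0331447.1) | C=C1C(=O)O[C@@H]2/C=C(/CO)CC/C=C(/C=O)[C@H](O)[C@@H](OC(=O)[C@@H](C)CC)[C@@H]12 | target

## Step count and least certain steps

Total step count: 23. Longest linear sequence: 20 steps (steps 1–11 and 15–23); steps 12–14 form the second branch.

**Step 15 (key step).** The alkenylcopper may add to the aldehyde too slowly at the temperature at which its geometry is stable. Warming would then cause isomerisation through the allenolate and loss of alkene geometry. Incomplete chelation would lower facial selectivity at C9. Fallback: the two bond formations are separated. Starting from 21 (with 22), the alkenylcopper 25 is made as in step 15 but quenched with I2 to give methyl (2Z)-2-iodo-6-{[tert-butyl(diphenyl)silyl]oxymethyl}hepta-2,6-dienoate F1. Iodine–magnesium exchange (i-PrMgCl·LiCl, THF, −78 °C) gives the alkenylmagnesium chloride F2, a stronger nucleophile that adds to 16 (premixed with MgBr2·OEt2) under the same chelation control. The route is rejoined at 26.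

**Step 17.** Ruthenium may load slowly on either hindered alkene, so that intermolecular metathesis or alkene migration outruns ring closure. Partial formation of the ring-trans alkene cannot be ruled out beforehand. Fallback: the closure is moved to a less encumbered substrate. Starting from 26, Bu4NF/AcOH frees the C15 hydroxyl to give the acyclic diol F3. Ring-closing metathesis of F3, in which a free allylic hydroxyl sits next to the 1,1-disubstituted alkene (smaller, and known to assist metathesis), gives the macrocyclic diol F4. TBDPSCl/imidazole silylates the primary hydroxyl to give the C15 silyl ether F5, and TBSOTf/2,6-lutidine then caps C9. The route is rejoined at 28.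

**Step 20.** If step 19 has reduced part of the lactol further, the secondary allylic O6 hydroxyl may be oxidised. The oxidation may also stall before the lactol is converted. Fallback: the two oxidations are done one at a time. Starting from 33, Ag2CO3 on Celite (toluene, reflux) oxidises the lactol selectively to give the hydroxy lactone F6. Dess–Martin periodinane then oxidises the remaining primary allylic alcohol. The route is rejoined at 34.

**Step 9.** The PMB ether may be lost by acid-induced benzylic C–O cleavage before the furanoside is hydrolysed. Fallback: the acid step is placed before the PMB group exists. Starting from 9, aqueous trifluoroacetic acid removes the acetonide and the tert-butyl group to give the bicyclic lactone lactol F7. TBDPSCl/imidazole protects the anomeric hydroxyl to give the anomeric silyl ether F8. LiOH, then NaH/PMBCl (as in step 8), gives the bis-PMB compound F9. Bu4NF/AcOH then frees the lactol. The route is rejoined at 13.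

**Step 13.** On warming, silicon may migrate from oxygen to the lithiated carbon, the alkenyllithium may undergo β-elimination, or the epoxide may oligomerise under BF3. Fallback: the two carbons are added by cross-coupling. Starting from 18, coupling with BrZnCH2CO2t-Bu under Pd(PPh3)4 catalysis (THF, 60 °C) gives tert-butyl 3-{[tert-butyl(diphenyl)silyl]oxymethyl}but-3-enoate F10. LiAlH4 (Et2O, 0 °C) reduces the ester to the alcohol. The route is rejoined at 20.

## Further compounds

F1 | step 15 | methyl (2Z)-2-iodo-6-{[tert-butyl(diphenyl)silyl]oxymethyl}hepta-2,6-dienoate | COC(=O)/C(I)=C/CCC(=C)CO[Si](c1ccccc1)(c1ccccc1)C(C)(C)C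
F2 | step 15 | [(1Z)-1-(methoxycarbonyl)-5-{[tert-butyl(diphenyl)silyl]oxymethyl}hexa-1,5-dien-1-yl]magnesium chloride | COC(=O)/C([Mg]Cl)=C/CCC(=C)CO[Si](c1ccccc1)(c1ccccc1)C(C)(C)C
F3 | step 17 | methyl (2E)-2-[(1S,2S)-2-[(2R,3S)-2-ethenyl-5-oxooxolan-3-yl]-1-hydroxy-2-(4-methoxybenzyloxy)ethyl]-6-(hydroxymethyl)hepta-2,6-dienoate | C=C[C@H]1OC(=O)C[C@@H]1[C@H](OCc1ccc(OC)cc1)[C@@H](O)/C(C(=O)OC)=C\CCC(=C)CO
F4 | step 17 | methyl 9,15-dihydroxy-8-(PMBO)germacra-1(10),4-dien-12,6-olid-14-oate (ring-cis alkenes) | C1C(=O)O[C@@H]2/C=C(/CO)CC/C=C(/C(=O)OC)[C@H](O)[C@@H](OCc3ccc(OC)cc3)[C@@H]12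
F5 | step 17 | methyl 9-hydroxy-15-(TBDPSO)-8-(PMBO)germacra-1(10),4-dien-12,6-olid-14-oate | C1C(=O)O[C@@H]2/C=C(/CO[Si](c3ccccc3)(c3ccccc3)C(C)(C)C)CC/C=C(/C(=O)OC)[C@H](O)[C@@H](OCc3ccc(OC)cc3)[C@@H]12
F6 | step 20 | 14-hydroxy-9-(TBSO)-15-(TBDPSO)-8-(PMBO)germacra-1(10),4,11(13)-trien-12,6-olide | C=C1C(=O)O[C@@H]2/C=C(/CO[Si](c3ccccc3)(c3ccccc3)C(C)(C)C)CC/C=C(/CO)[C@H](O[Si](C)(C)C(C)(C)C)[C@@H](OCc3ccc(OC)cc3)[C@@H]12
F7 | step 9 | 3-C-(carboxymethyl)-3,5,6-trideoxy-D-lyxo-hex-5-enofuranose 2,3-γ-lactone (lactol anomers) | C=C[C@H]1OC(O)[C@H]2OC(=O)C[C@@H]12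
F8 | step 9 | 1-O-TBDPS derivative of F7 | C=C[C@H]1OC(O[Si](c2ccccc2)(c2ccccc2)C(C)(C)C)[C@H]2OC(=O)C[C@@H]12
F9 | step 9 | 4-methoxybenzyl [1-O-TBDPS-3,5,6-trideoxy-2-O-(4-methoxybenzyl)-D-lyxo-hex-5-enofuranos-3-C-yl]acetate | C=C[C@H]1OC(O[Si](c2ccccc2)(c2ccccc2)C(C)(C)C)[C@@H](OCc2ccc(OC)cc2)[C@H]1CC(=O)OCc1ccc(OC)cc1
F10 | step 13 | tert-butyl 3-{[tert-butyl(diphenyl)silyl]oxymethyl}but-3-enoate | C=C(CC(=O)OC(C)(C)C)CO[Si](c1ccccc1)(c1ccccc1)C(C)(C)C
A1 | alternative 1 | 9-(TBSO)-6,12-bis(TESO)-15-(TBDPSO)-14-oxogermacra-1(10),4,11(13)-trien-8-yl (2S)-2-methylbutanoate | C=C(CO[Si](CC)(CC)CC)[C@H]1[C@H](O[Si](CC)(CC)CC)/C=C(/CO[Si](c2ccccc2)(c2ccccc2)C(C)(C)C)CC/C=C(/C=O)[C@H](O[Si](C)(C)C(C)(C)C)[C@H]1OC(=O)[C@@H](C)CC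
A2 | alternative 1 | cyclobutene precursor of A1 (C5=C11 in the four-membered ring, O6 and C8 cis on it) | C=C(CO[Si](c1ccccc1)(c1ccccc1)C(C)(C)C)CC/C=C(/C=O)[C@H](O[Si](C)(C)C(C)(C)C)[C@@H](OC(=O)[C@@H](C)CC)[C@@H]1[C@H](O[Si](CC)(CC)CC)C=C1CO[Si](CC)(CC)CC
A3 | alternative 2 | cyclodeca-2,6-dienone with 8-OPMB, 9-OMOM, 14-OTBS and 15-OTBDPS (C6 ketone, both alkenes ring-cis) | O=C1/C=C(/CO[Si](c2ccccc2)(c2ccccc2)C(C)(C)C)CC/C=C(/CO[Si](C)(C)C(C)(C)C)[C@H](OCOC)[C@@H](OCc2ccc(OC)cc2)C1
A4 | alternative 2 | cis-1,2-dialkenylcyclohex-2-enol precursor of A3 (PMB enol ether E, MOM enol ether Z) | O[C@]1(/C=C/OCc2ccc(OC)cc2)C=C(CO[Si](c2ccccc2)(c2ccccc2)C(C)(C)C)CC[C@H]1/C(CO[Si](C)(C)C(C)(C)C)=C/OCOC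
A5 | alternative 3 | ten-membered diene with a phenylsulfonyl group on C3 (C3 epimers) | C=C(CO[Si](CC)(CC)CC)[C@H]1[C@H](O[Si](CC)(CC)CC)/C=C(/CO[Si](c2ccccc2)(c2ccccc2)C(C)(C)C)C(S(=O)(=O)c2ccccc2)C/C=C(/CO[Si](CC)(CC)CC)[C@H](O[Si](C)(C)C(C)(C)C)[C@H]1OCc1ccc(OC)cc1
A6 | alternative 3 | acyclic C2 allylic bromide / C3 allylic phenyl sulfone precursor of A5 | C=C(CO[Si](CC)(CC)CC)[C@@H]([C@H](O[Si](CC)(CC)CC)/C=C(/CO[Si](c1ccccc1)(c1ccccc1)C(C)(C)C)CS(=O)(=O)c1ccccc1)[C@H](OCc1ccc(OC)cc1)[C@@H](O[Si](C)(C)C(C)(C)C)/C(CO[Si](CC)(CC)CC)=C\CBr
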